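(The data were generated by integration for an exercise.)

At early times in the beta run side product led, 24.3% against 23.3% of target at 15.0 h, and target passed it later. So in beta the share at that reading was not yet the last share read.

| flask | substrate | temperature | remark | time |
|---|---|---|---|---|
| beta | 0.025 M | 15 °C | run made earlier |  |
| epsilon | 0.038 M | 50 °C | run made earlier |  |
| maple | 0.050 M | 80 °C |  | 2.5 h |
| ash | 0.050 M | 20 °C |  | 2.5 h |
| alder | 0.050 M | 50 °C |  | 2.5 h |

| run | time / h | target / % | side product / % |
|---|---|---|---|
| beta | 15.0 | 23.3 | 24.3 |
| beta | 30.0 | 44.7 | 39.7 |
| beta | 50.0 | 53.0 | 44.2 |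
| beta | 60.0 | 53.2 | 44.7 |
| beta | 72.0 | 54.0 | 44.7 |
| epsilon | 3.00 | 49.3 | 50.5 |
| epsilon | 6.00 | 48.6 | 50.8 |
| epsilon | 8.00 | 49.5 | 50.8 |
| epsilon | 12.0 | 49.2 | 50.6 |

(standard deviation of a reading: 0.3 percentage points)

- percentages count the substrate that a species holds: one homo dimer counts as two
- steps that have been proposed: substrate -> intermediate A; intermediate A -> intermediate B; intermediate B -> side product; intermediate B <-> intermediate C; intermediate C -> intermediate D; intermediate D -> target; 2 substrate -> homo dimer

* the flask that comes out highest in share of target in all that became target or side product, or "all alike" when all lie within 1.5 percentage points (maple / ash / alder / all alike)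
* share of target in all that became target or side product, maple
* share of target in all that became target or side product, ash
* share of target in all that became target or side product, alder

I turned the settings one at a time. By hand, the amount of substrate should do little, since the steps on to target and side product are first order and the charge cancels from the share (the selectivity). The balances of the two runs reached 98.7% and 99.8%, so little went elsewhere.

The last share fell from 54.7% in beta to 49.3% in epsilon; the charge differed as well as the temperature, but by hand the charge cancels, so I read the fall as heat and put maple lower than alder.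

For time I counted half-lives. The remainder of side product in beta gave a half-life

h_b = 7.39 h

and epsilon, whose first two readings differ by scatter, gave a rough figure that I took as an upper mark

h_e = 0.406 h

So, on these two rough figures, the half-life halves about once per

D = 8.36 K

which for ash gives

h_a = 4.88 h, n = 0.512

This n, the time of a run over the half-life at its temperature, is an estimate, on the low side if h_e is too long. Alder counts about 6.16 or more. Ash stands below one, while beta at its first reading had 2.03 and a share of 48.9%. Ash would match that reading if its 5.00 K of extra warmth gave a speed-up of 6.00. I therefore put ash below that share, and alder, at the 49.3% of epsilon, above it.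

The forecast said alder, with maple 45.5%, ash 30% and alder 49.3%: “Ash is the trap.”

The flasks gave maple 44.3%, ash 30.2% and alder 49.1%, so alder came out highest.

    substrate → intermediate A (k = 0.00220 /s, Ea = 92.0 kJ/mol)
    intermediate A → intermediate B (k = 6.90 × 10⁻⁵ /s, Ea = 89.0 kJ/mol)
    intermediate B → side product (k = 2.90 × 10⁻⁵ /s, Ea = 100 kJ/mol)
    intermediate B ⇌ intermediate C (K = 0.190, k = 4.00 × 10⁻⁵ /s, Ea = 98.0 kJ/mol, ΔH = −13.0 kJ/mol)
    intermediate C → intermediate D (k = 0.00110 /s, Ea = 97.0 kJ/mol)
    intermediate D → target (k = 2.30 × 10⁻⁴ /s, Ea = 92.0 kJ/mol)
    2 substrate → homo dimer (k = 5.70 × 10⁻⁴ /M/s, Ea = 52.0 kJ/mol)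
    (constants at 20 °C)

In ash the half-life of intermediate A by its step to intermediate B was 2.79 h, longer than the 2.5 h of the run, a count of 0.896 against my estimate of 0.512, and at the end of that run intermediate A still held 54.8% while intermediate B, each step taken net, was made 1.82 times faster than used up. For a flask like ash but at 45 °C, with the same charge and time, my count gave about 4.07, and that flask ended at a share of 49.9% with intermediate B at 0.00837%.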